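**Retrosynthetic overview**
1. Target ⇒ its 5,7-di-O-benzyl ether, so the last step is only a hydrogenolysis.
2. Pyranone C ring (O1–C2 and C3–OH bonds) ⇒ one-pot Claisen–Schmidt / Algar–Flynn–Oyamada reaction of 4,6-di-O-benzylphloroacetophenone with (R)-3-hydroxy-2,2-dimethylchroman-6-carbaldehyde.
3. Key disconnection: the two C–O bonds of the hydroxychroman (C3–OH and O1–C2) ⇒ phenol-directed asymmetric epoxidation / 6-endo cycloetherification of 4-hydroxy-3-prenylbenzaldehyde. This sets the only stereocentre.
4. 4-Hydroxy-3-prenylbenzaldehyde ⇒ 4-hydroxybenzaldehyde + prenyl bromide.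
5. Ring order: the dihydropyran ring of the chroman first, the pyranone C ring second. Both benzene rings are bought.

Assumption: the stereocentre (chroman C3) reads as (R). Which antipode of the bis-hydroxamic acid ligand gives (R)-4 is to be established by chiral HPLC against material from the step 2 fallback, and both antipodes are commercial.

**Step 1**
Reactants: 1 p-hydroxybenzaldehyde (4-hydroxybenzaldehyde); 2 prenyl bromide (1-bromo-3-methylbut-2-ene)
Product: 3 o-prenylphenol aldehyde [4-hydroxy-3-(3-methylbut-2-en-1-yl)benzaldehyde]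
Conditions: KOH (1.0 equiv), H2O, rt, 24 h
Reagents that add atoms: none
Why: Phenoxide C-alkylation; in water the phenoxide oxygen is heavily hydrogen-bonded, so the soft allylic bromide is taken up (SN2, linear prenyl) at the free ortho carbon (para is blocked by CHO), and the O-prenyl ether and recovered 1 are separated by base extraction and chromatography.

**Step 2**
Reactants: 3 o-prenylphenol aldehyde
Product: 5 chromanol aldehyde [(3R)-3-hydroxy-2,2-dimethyl-3,4-dihydro-2H-chromene-6-carbaldehyde], via (R)-epoxide 4 (not isolated)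
Conditions: Hf(OtBu)4 (10 mol %), trans-N,N'-dihydroxy-N,N'-bis(diphenylacetyl)cyclohexane-1,2-diamine (12 mol %; whichever enantiomer leads to (R)-4), DMPU (20 mol %), 4 Å MS, cumene hydroperoxide (1.2 equiv), toluene, 0 °C, 24–48 h; then CSA (20 mol %), 0 °C → rt
Reagents that add atoms: cumene hydroperoxide, CC(C)(OO)c1ccccc1
Why: Proposed new method: the acidic phenol of 3 exchanges onto the d0, redox-inert Hf(IV) centre held by the C2-symmetric dianionic bis-hydroxamate, and cumyl hydroperoxide binds to the same metal; the rigid o-phenylene tether (a conformationally locked bishomoallylic "alcohol") swings the prenyl C=C under the activated peroxide oxygen so that only the Re face of the CH= carbon is open between the diphenylmethyl walls, giving (R)-epoxide 4, while undirected Hf/hydroperoxide epoxidation of an isolated alkene is negligible; catalytic CSA then lets the phenol oxygen open 4 at the tertiary, cation-stabilising carbon (6-endo, forming O1–C2) without touching the C3–O bond, so the ee of 4 passes unchanged into (R)-5; the closest known reaction types are the Zr/Hf- and V-bis-hydroxamic acid hydroxyl-directed epoxidations of aliphatic homoallylic and bishomoallylic alcohols and the racemic VO(acac)2/TBHP–acid oxidative cyclisation of o-prenylphenols, and what is new is a phenol as directing group in the asymmetric version and its merger with the ring closure.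

**Step 3**
Reactants: 6 phloroacetophenone (2',4',6'-trihydroxyacetophenone)
Product: 7 dibenzyl ketone [1-[2,4-bis(benzyloxy)-6-hydroxyphenyl]ethan-1-one]
Conditions: BnBr (2.1 equiv), K2CO3 (2.2 equiv), acetone, reflux, 8 h
Reagents that add atoms: benzyl bromide, BrCc1ccccc1
Why: Williamson etherification; the remaining ortho OH is chelated to the acetyl C=O and is the least nucleophilic, so two equivalents of BnBr stop at the 4,6-dibenzyl ether.

**Step 4**
Reactants: 5 chromanol aldehyde; 7 dibenzyl ketone
Product: 10 dibenzyl flavonol [5,7-bis(benzyloxy)-3-hydroxy-2-[(3R)-3-hydroxy-2,2-dimethylchroman-6-yl]-4H-chromen-4-one], via chalcone 8 (not isolated), via dihydroflavonol 9 (not isolated)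
Conditions: KOH (50% aq, 10 equiv), EtOH–THF, rt, 36 h; then 30% H2O2 (6 equiv), 0 °C → rt, 5 h; then 1 M HCl
Reagents that add atoms: hydrogen peroxide, OO
Why: Claisen–Schmidt condensation gives (E)-chalcone 8, and the Algar–Flynn–Oyamada reaction (HOO− attack on the enone, 6-endo closure of the 2'-phenoxide on the β-carbon that the para-alkoxy B ring activates, then oxidation of 9 by excess alkaline H2O2) forms O1–C2 and C3–OH; the two transient centres of 9 are erased and the remote, non-enolisable carbinol centre is untouched.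

**Step 5**
Reactants: 10 dibenzyl flavonol
Product: 11 target [3,5,7-trihydroxy-2-[(3R)-3-hydroxy-2,2-dimethylchroman-6-yl]-4H-chromen-4-one]
Conditions: H2 (1 atm), 10% Pd/C, EtOAc–MeOH 1:1, rt
Reagents that add atoms: none
Why: Catalytic hydrogenolysis of the two benzyl aryl ethers under neutral conditions; the flavonol double bond, the aryl tert-alkyl ether and the homobenzylic carbinol (the chroman has no benzylic C–O bond) are inert, so (R) is kept.

**Compound list**
1 | 4-hydroxybenzaldehyde | O=Cc1ccc(O)cc1 | starting material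
2 | prenyl bromide (1-bromo-3-methylbut-2-ene) | CC(C)=CCBr | starting material
3 | 4-hydroxy-3-(3-methylbut-2-en-1-yl)benzaldehyde | CC(C)=CCc1cc(C=O)ccc1O | intermediate
4 | 3-{[(2R)-3,3-dimethyloxiran-2-yl]methyl}-4-hydroxybenzaldehyde | CC1(C)O[C@@H]1Cc1cc(C=O)ccc1O | intermediate (not isolated)
5 | (3R)-3-hydroxy-2,2-dimethyl-3,4-dihydro-2H-chromene-6-carbaldehyde | CC1(C)Oc2ccc(C=O)cc2C[C@H]1O | intermediate
6 | 2',4',6'-trihydroxyacetophenone | CC(=O)c1c(O)cc(O)cc1O | starting material
7 | 1-[2,4-bis(benzyloxy)-6-hydroxyphenyl]ethan-1-one | CC(=O)c1c(O)cc(OCc2ccccc2)cc1OCc1ccccc1 | intermediate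
8 | (E)-1-[2,4-bis(benzyloxy)-6-hydroxyphenyl]-3-[(3R)-3-hydroxy-2,2-dimethylchroman-6-yl]prop-2-en-1-one | CC1(C)Oc2ccc(/C=C/C(=O)c3c(O)cc(OCc4ccccc4)cc3OCc3ccccc3)cc2C[C@H]1O | intermediate (not isolated)
9 | trans-5,7-bis(benzyloxy)-3-hydroxy-2-[(3R)-3-hydroxy-2,2-dimethylchroman-6-yl]chroman-4-one (both trans C2/C3 diastereomers; these centres are erased) | CC1(C)Oc2ccc(C3Oc4cc(OCc5ccccc5)cc(OCc5ccccc5)c4C(=O)C3O)cc2C[C@H]1O | intermediate (not isolated)
10 | 5,7-bis(benzyloxy)-3-hydroxy-2-[(3R)-3-hydroxy-2,2-dimethylchroman-6-yl]-4H-chromen-4-one | CC1(C)Oc2ccc(-c3oc4cc(OCc5ccccc5)cc(OCc5ccccc5)c4c(=O)c3O)cc2C[C@H]1O | intermediate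
11 | 3,5,7-trihydroxy-2-[(3R)-3-hydroxy-2,2-dimethylchroman-6-yl]-4H-chromen-4-one | CC1(C)Oc2ccc(-c3oc4cc(O)cc(O)c4c(=O)c3O)cc2C[C@H]1O | target

**Total steps:** 5. **Longest linear sequence:** 4 (steps 1, 2, 4, 5; step 3 is a side branch).

**Three steps most likely to fail**

*Step 2 (the new step).*
- Risks: an aryloxide may give weak facial control compared with an alkoxide director. The ring may close 5-exo to the 2-(2-hydroxypropan-2-yl)dihydrobenzofuran. The hydroperoxide may attack the CHO group.
- Fallback: this uses known chemistry and sets the stereocentre on a chromene instead of on the prenyl group. It sets out from 3 and comes back at 5.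
- DDQ in refluxing dioxane dehydrogenates 3 through the o-quinone methide and 6π-electrocyclisation to 2,2-dimethyl-2H-chromene-6-carbaldehyde F1.
- Jacobsen–Katsuki epoxidation with (R,R)-Mn(salen)Cl and mCPBA/NMO in CH2Cl2 at −78 °C gives (3R,4R)-3,4-epoxy-2,2-dimethylchromane-6-carbaldehyde F2.
- LiAlH4 in THF delivers hydride to the benzylic C4 and also reduces the aldehyde, giving (3R)-6-(hydroxymethyl)-2,2-dimethylchroman-3-ol F3.
- MnO2 in CH2Cl2 re-oxidises only the benzylic primary alcohol and returns 5.

*Step 4.*
- Risk: the 6'-benzyloxy group can steer the Algar–Flynn–Oyamada reaction toward 5-exo closure and aurone formation.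
- Fallback: the ring is closed first and oxygen is put on C3 afterwards. It sets out from 8, now isolated after the Claisen–Schmidt stage, and comes back at 10.
- Catalytic I2 in DMSO at 120–130 °C cyclodehydrogenates 8 to 5,7-bis(benzyloxy)-2-[(3R)-3-hydroxy-2,2-dimethylchroman-6-yl]-4H-chromen-4-one F4.
- LDA (3 equiv, one of which is consumed by the free alcohol) in THF at −78 °C lithiates C3. The anion is trapped with B(OMe)3 and oxidised with H2O2/AcOH to 10.

*Step 1.*
- Risk: O-alkylation and double alkylation keep the yield of the C-prenyl product modest.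
- Fallback: cross-coupling replaces phenoxide alkylation. It sets out from 1 and comes back at 3.
- Br2 in CHCl3–MeOH at 0 °C gives 3-bromo-4-hydroxybenzaldehyde F5.
- A ligand-controlled α-selective Suzuki–Miyaura coupling with commercial prenylboronic acid pinacol ester (Pd(OAc)2, bulky biarylphosphine, K3PO4, aq. THF, 40 °C) gives 3.

**Further compounds**
F1 | step 2 | 2,2-dimethyl-2H-chromene-6-carbaldehyde | CC1(C)C=Cc2cc(C=O)ccc2O1
F2 | step 2 | (3R,4R)-3,4-epoxy-2,2-dimethylchromane-6-carbaldehyde | CC1(C)Oc2ccc(C=O)cc2[C@H]3O[C@@H]13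
F3 | step 2 | (3R)-6-(hydroxymethyl)-2,2-dimethylchroman-3-ol | CC1(C)Oc2ccc(CO)cc2C[C@H]1O
F4 | step 4 | 5,7-bis(benzyloxy)-2-[(3R)-3-hydroxy-2,2-dimethylchroman-6-yl]-4H-chromen-4-one | CC1(C)Oc2ccc(-c3cc(=O)c4c(OCc5ccccc5)cc(OCc5ccccc5)cc4o3)cc2C[C@H]1O
F5 | step 1 | 3-bromo-4-hydroxybenzaldehyde | O=Cc1ccc(O)c(Br)c1
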